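## Analysis of the target

2'-O-Methylperlatolic acid (22) is a depside: two 1,2,4,6-tetrasubstituted benzene rings joined by one ester. Ring A (C1–C6) is the 2-hydroxy-4-methoxy-6-pentylbenzoyl unit. Its carbonyl carbon C7 is esterified by the C4' oxygen of ring B (C1'–C6'), a 2'-methoxy-6'-pentylbenzoic acid.

There is no stereocentre and no stereogenic double bond, so the problem is one of constitution only. Five oxygen functions must emerge differentiated on two rings with the same carbon skeleton: the chelated free OH at C2, OMe at C4 and at C2', the acylated oxygen at C4', and the free CO2H at C1'.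

The sensitive group is the aryl ester C7(=O)–O–C4'. It is an activated acyl donor towards alkoxides, hydroxide and amines, so the ring B acid must be released without base. The electron-rich, di-ortho-substituted acid at C1' also does not tolerate hot strong acid (decarboxylation).

The classical difficulty is the depside bond itself. C7 sits between the C2 oxygen and the C6 pentyl group and is deactivated by two donor oxygens, while the C4' phenol is a weak nucleophile because it is para to a carbonyl group.

The feature the plan exploits is this. In both rings a carbonyl-bearing carbon is bonded directly to the pentyl-bearing carbon (C1–C6 in ring A, C1'–C6' in ring B). The remaining four ring carbons (C2–C5 and C2'–C5') carry oxygen on the first and third and hydrogen on the second and fourth. Each ring is therefore the imprint of an oct-2-ynoate (C7, C1, C6 and the pentyl chain) joined to a 1,1,3-trioxygenated buta-1,3-diene. The only difference between the rings, which oxygen carries the methyl group, can be written into the diene.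

## Retrosynthetic reasoning

**22 ⇒ 21.** The first cut is the benzyl–oxygen bond of the C1' carboxyl group. A benzyl ester comes off by hydrogenolysis under neutral conditions that leave the aryl ester C7(=O)–O–C4' alone. The forward step has nothing else to achieve.

**21 ⇒ 13 + 18 (key disconnection).** Ring A is taken apart completely by cutting C1–C2 and C5–C6. C7, C1, C6 and the pentyl chain stay behind as an oct-2-ynoyl group on the C4' oxygen (aryl ynoate 13). C2–C5 with both oxygens leave as the vinylketene silyl acetal 18. The cut is made here and not at the C7–O bond because that bond is hard to form only while ring A exists, when C7 is flanked by two ortho substituents. Before ring A exists the same bond is an ordinary ester of an unhindered acid. The gain is that one step creates a whole aromatic ring with its four substituents in their final state (free OH at C2, OMe at C4, pentyl at C6, the depside carbonyl at C1), with no protecting group on ring A and no hindered coupling. The forward reaction must be a regioselective [4+2] cycloaddition with aromatisation, in which the silyl methyl acetal carbon of 18 becomes C2–OH and its enol ether carbon becomes C4–OMe.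

**13 ⇒ 12 + 1.** The ester bond C7–O(C4') is now cut between phenol 12 and oct-2-ynoic acid 1. At this stage the acyl carbon hangs on an sp carbon with no ortho substituents, so the forward step is a routine carbodiimide esterification of the only free hydroxyl group of 12.

**12 ⇒ 2 + 9.** Ring B is disconnected in the same way, at C1'–C2' and C5'–C6', into benzyl oct-2-ynoate 2 and diene 9. Diene 9 carries two methoxy groups on its terminal carbon and the silyloxy group on C3, the reverse of the arrangement in 18. The same cycloaddition therefore leaves OMe at C2' and a free OH at C4', exactly the oxygen the next step acylates. Both rings thus come from one alkyne building block, and the methylation pattern is decided by the choice of diene.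

**2 ⇒ 1.** The benzyl ester is traced back to commercial oct-2-ynoic acid 1 by O-alkylation of its carboxylate.

**18 ⇒ 16 ⇒ 14.** Diene 18 is the O-silylated extended enolate of the vinylogous carbonate 16. Compound 16 is the enol methyl ether of methyl acetoacetate 14.

**9 ⇒ 8 ⇒ 6 ⇒ 3 + 4.** Diene 9 is the silyl enol ether of the acylketene acetal 8. Compound 8 arises by exchanging both vinylic chlorines of dichloroenone 6 for methoxy groups. Compound 6 is the acylation product of 1,1-dichloroethene 4 with acetyl chloride 3. All three steps use bulk chemicals.

## Alternatives that were turned down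

**Alternative 1:** the textbook disconnection of the depside ester C7–O(C4') between two finished rings.
- Forward key step: carbodiimide or trifluoroacetic anhydride coupling of 2-(benzyloxy)-4-methoxy-6-pentylbenzoic acid A1 with phenol 12 to give the dibenzyl-protected depside A2, then double hydrogenolysis to 22.
- Why turned down: the carboxyl carbon of A1 is shielded by two ortho substituents and deactivated by two donor oxygens, and 12 is a phenol para to an ester. The acylation is therefore slow and prone to N-acylurea and anhydride side paths.
- A1 also needs its own sequence of about five steps from a purchased 5-alkylresorcinol (introduction of the carboxyl carbon, selective 4-O-methylation, 2-O-protection, adjustment to the acid). Its OH/OMe pattern rests on chelation-dependent protecting-group steps.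
- No ring is constructed, and the step count is higher than in the chosen route.

**Alternative 2:** a biomimetic construction of ring A by aldol closure of the C1–C6 bond in a polyketide chain already attached to the C4' oxygen.
- Forward key step: thermolysis of 6-(2,4-dioxononyl)-2,2-dimethyl-4H-1,3-dioxin-4-one A3 in the presence of 12. The acylketene is trapped as the aryl 3,5,7-trioxododecanoate A4. Base-mediated aldol condensation and dehydration give the 2,4-dihydroxy depside ester A5, and selective 4-O-methylation gives 21.
- Why turned down: in A4 the aryl ester is an activated acyl donor six atoms away from the C5 enol oxygen. Lactonisation to the pyrone A6 with expulsion of 12 competes directly with the desired C-cyclisation.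
- A3 costs three to four steps.
- The ring emerges with two free hydroxyl groups, so a further regioselective methylation is needed. The ring construction does not itself put the substituents in place.

**Alternative 3:** a [3+3] cyclocondensation that forms C3–C4 and C1–C6 of ring A from a 1,3-bis(silyloxy)diene and a 1,3-dielectrophile.
- Forward key step: acetoacetylation of 12 to the aryl acetoacetate A7, double silylation to the bis(silyloxy)diene A8, and TiCl4-mediated cyclocondensation with 1,1-dimethoxyoct-1-en-3-one A9 to give 21.
- Why turned down: the second enolisation of A7 needs a strong base, and the enolate of an aryl β-keto ester fragments by loss of the phenoxide (acylketene formation).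
- TiCl4 would chelate the ortho-methoxy benzoate of ring B, with a risk of demethylation or loss of the benzyl group.
- A9 needs its own synthesis, and four steps follow 12 where the chosen route needs two.

Key step: step 9

## Route

Remark on the chemistry: the target has no stereocentre. The ketene acetal geometry of 7, 17 and 18 and the configuration of the acetal carbon of 19 are left undefined, because they are erased in the following bond-forming events. Ring A is numbered C1–C6 with carbonyl carbon C7, ring B C1'–C6'.

Step 1
Reactants: 1 oct-2-ynoic acid
Product: 2 benzyl oct-2-ynoate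
Conditions: BnBr, K2CO3, DMF, rt
Reagents that add atoms: benzyl bromide, BrCc1ccccc1
Why: O-Alkylation of the carboxylate (SN2 on the benzylic bromide); the acid needs no activation, so the triple bond is not exposed to nucleophilic catalysts, and the benzyl ester can be removed at the end without touching the aryl ester.

Step 2
Reactants: 3 acetyl chloride; 4 1,1-dichloroethene
Product: 6 4,4-dichlorobut-3-en-2-one, via 4,4,4-trichlorobutan-2-one 5 (not isolated)
Conditions: AlCl3 (1.1 equiv), CH2Cl2, 0 °C to rt; ice/aq. HCl; then steam distillation
Reagents that add atoms: none
Why: Lewis acid-mediated acylation of an alkene (Friedel–Crafts-type, Kondakov acylation): the acylium ion adds to the CH2 terminus to give the chlorine-stabilised cation, chloride capture gives 5, and β-elimination of HCl on steam distillation gives the conjugated enone 6.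

Step 3
Reactants: 6 4,4-dichlorobut-3-en-2-one
Product: 8 4,4-dimethoxybut-3-en-2-one, via 4-chloro-4-methoxybut-3-en-2-one 7 (not isolated)
Conditions: NaOMe (2.0 equiv), MeOH, −10 to 0 °C
Reagents that add atoms: sodium methoxide, [Na+].[O-]C
Why: Two successive addition–elimination reactions (nucleophilic vinylic substitution) at the β-carbon of the β,β-dichloro enone; exactly two equivalents of methoxide at low temperature should stop at the acylketene acetal.

Step 4
Reactants: 8 4,4-dimethoxybut-3-en-2-one
Product: 9 1,1-dimethoxy-3-(trimethylsilyloxy)buta-1,3-diene
Conditions: Me3SiCl, Et3N, ZnCl2 (cat.), Et2O/toluene, rt to 40 °C; filtration, distillation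
Reagents that add atoms: chlorotrimethylsilane, C[Si](C)(C)Cl
Why: Silyl enol ether formation under the amine/ZnCl2 conditions used for 2-silyloxy dienes; the methyl group is the only enolisable position of 8, so the cross-conjugated diene 9 is the only silyl enol ether that can form.

Step 5
Reactants: 2 benzyl oct-2-ynoate; 9 1,1-dimethoxy-3-(trimethylsilyloxy)buta-1,3-diene
Product: 12 benzyl 4-hydroxy-2-methoxy-6-pentylbenzoate, via cyclohexadiene cycloadduct 10 (not isolated), via aryl trimethylsilyl ether 11 (not isolated)
Conditions: 9 (2 equiv), neat, 120 °C, sealed tube; then 1 M HCl, THF, rt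
Reagents that add atoms: none
Why: Thermal Diels–Alder reaction followed by aromatisation: the electron-rich CH2 terminus of 9 bonds to the pentyl-bearing β-carbon of the ynoate and the acetal carbon to the α-carbon, 1,4-elimination of methanol from 10 gives arene 11, and the acidic work-up cleaves its silyl ether. The acetal carbon thus becomes C2'–OMe and the silyloxy carbon the free C4' phenol, with no protecting-group step.

Step 6
Reactants: 12 benzyl 4-hydroxy-2-methoxy-6-pentylbenzoate; 1 oct-2-ynoic acid
Product: 13 benzyl 2-methoxy-4-(oct-2-ynoyloxy)-6-pentylbenzoate
Conditions: DCC, DMAP (5 mol%), CH2Cl2, 0 °C to rt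
Reagents that add atoms: none
Why: Steglich esterification; the carboxyl group of 1 sits on an sp carbon and is unhindered, the phenol is the only nucleophilic site of 12, and low temperature with little DMAP keeps conjugate addition to the ynoate in check. The depside bond C7–O is thereby made before ring A exists.

Step 7
Reactants: 14 methyl acetoacetate
Product: 16 methyl (E)-3-methoxybut-2-enoate, via methyl 3,3-dimethoxybutanoate 15 (not isolated)
Conditions: HC(OMe)3, H2SO4 (cat.), MeOH, rt; then distillation
Reagents that add atoms: trimethyl orthoformate, COC(OC)OC
Why: Acid-catalysed ketalisation by the orthoformate and loss of methanol from ketal 15 on distillation; the conjugated (E)-enol ether is the thermodynamically favoured isomer.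

Step 8
Reactants: 16 methyl (E)-3-methoxybut-2-enoate
Product: 18 1,3-dimethoxy-1-(trimethylsilyloxy)buta-1,3-diene, via lithium dienolate 17 (not isolated)
Conditions: LiN(iPr)2, THF, −78 °C; then Me3SiCl, −78 °C to rt; distillation
Reagents that add atoms: chlorotrimethylsilane, C[Si](C)(C)Cl
Why: γ-Deprotonation of the vinylogous ester gives the extended enolate 17, which the hard silyl electrophile traps on oxygen (kinetic O-silylation) to give the vinylketene silyl acetal 18.

Step 9
Reactants: 13 benzyl 2-methoxy-4-(oct-2-ynoyloxy)-6-pentylbenzoate; 18 1,3-dimethoxy-1-(trimethylsilyloxy)buta-1,3-diene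
Product: 21 benzyl 4-[(2-hydroxy-4-methoxy-6-pentylbenzoyl)oxy]-2-methoxy-6-pentylbenzoate, via cyclohexadiene cycloadduct 19 (not isolated), via aryl trimethylsilyl ether 20 (not isolated)
Conditions: 18 (3 equiv), toluene, 100 °C, sealed tube; then 1 M HCl, THF, 0 °C to rt
Reagents that add atoms: none
Why: A normal-electron-demand Diels–Alder reaction between the electron-rich diene 18 and the ynoate triple bond of 13, followed by aromatisation; the closest known reaction type is the benzannulation of 1-alkoxy-1-silyloxy-3-alkoxybuta-1,3-dienes with 2-alkynoate esters and quinones, which gives 2-hydroxy-4-alkoxy arenes. Ring A is closed by an intermolecular [4+2] cycloaddition that forms C5–C6 and C1–C2, concerted but asynchronous with C5–C6 leading; should it turn stepwise (Michael addition, then closure of the allenoate carbon onto the oxocarbenium carbon), the same six-membered ring results. The selectivity the step needs is regiochemical: the CH2 terminus of 18 carries the largest HOMO coefficient because both the 3-methoxy group and the ketene acetal oxygens push electron density to it, and it bonds to the β-carbon of the ynoate, the pentyl-bearing carbon with the largest LUMO coefficient, which places pentyl at C6, the ester carbon C7 on C1, and the oxygens at C2 and C4. Cycloadduct 19 then loses methanol by 1,4-elimination (methoxy from the acetal carbon, the future C2, and a hydrogen from the future C5) to give the aryl silyl ether 20, which the acidic work-up cleaves, so C2 emerges as free OH and C4 keeps its methyl ether. The only new stereocentre, the acetal carbon of 19, forms racemic and is destroyed on aromatisation, so no stereocontrol is needed. Chemoselectivity rests on three points: a silyl ketene acetal without a Lewis acid does not acylate at ester carbonyls at this temperature, the benzyl ester and ring B are inert, and the aryl ester makes the alkyne more electron-poor than in an alkyl ynoate, which should speed the cycloaddition. The excess of 18 also scavenges the methanol released before it can transesterify the aryl ester, and the new C2 hydroxyl group is at once tied up in a hydrogen bond to the C7 carbonyl, which stabilises the product under the work-up.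

Step 10
Reactants: 21 benzyl 4-[(2-hydroxy-4-methoxy-6-pentylbenzoyl)oxy]-2-methoxy-6-pentylbenzoate
Product: 22 2'-O-methylperlatolic acid, 4-[(2-hydroxy-4-methoxy-6-pentylbenzoyl)oxy]-2-methoxy-6-pentylbenzoic acid
Conditions: H2 (1 atm), Pd/C (10% palladium on carbon), EtOAc, rt
Reagents that add atoms: none
Why: Hydrogenolysis of the benzyl ester over palladium on carbon; the neutral conditions leave the aryl ester, the methyl ethers and both arenes untouched, and the by-product is volatile.

## Compound list

1 | oct-2-ynoic acid | CCCCCC#CC(=O)O | starting material
2 | benzyl oct-2-ynoate | CCCCCC#CC(=O)OCc1ccccc1 | intermediate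
3 | acetyl chloride | CC(=O)Cl | starting material
4 | 1,1-dichloroethene | C=C(Cl)Cl | starting material
5 | 4,4,4-trichlorobutan-2-one | CC(=O)CC(Cl)(Cl)Cl | intermediate
6 | 4,4-dichlorobut-3-en-2-one | CC(=O)C=C(Cl)Cl | intermediate
7 | 4-chloro-4-methoxybut-3-en-2-one (double-bond geometry undefined) | CC(=O)C=C(Cl)OC | intermediate
8 | 4,4-dimethoxybut-3-en-2-one | CC(=O)C=C(OC)OC | intermediate
9 | 1,1-dimethoxy-3-(trimethylsilyloxy)buta-1,3-diene | C=C(O[Si](C)(C)C)C=C(OC)OC | intermediate
10 | benzyl 6,6-dimethoxy-2-pentyl-4-(trimethylsilyloxy)cyclohexa-1,4-diene-1-carboxylate | CCCCCC1=C(C(=O)OCc2ccccc2)C(OC)(OC)C=C(O[Si](C)(C)C)C1 | intermediate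
11 | benzyl 2-methoxy-6-pentyl-4-(trimethylsilyloxy)benzoate | CCCCCc1cc(O[Si](C)(C)C)cc(OC)c1C(=O)OCc1ccccc1 | intermediate
12 | benzyl 4-hydroxy-2-methoxy-6-pentylbenzoate | CCCCCc1cc(O)cc(OC)c1C(=O)OCc1ccccc1 | intermediate
13 | benzyl 2-methoxy-4-(oct-2-ynoyloxy)-6-pentylbenzoate | CCCCCC#CC(=O)Oc1cc(CCCCC)c(C(=O)OCc2ccccc2)c(OC)c1 | intermediate
14 | methyl acetoacetate (methyl 3-oxobutanoate) | CC(=O)CC(=O)OC | starting material
15 | methyl 3,3-dimethoxybutanoate | COC(=O)CC(C)(OC)OC | intermediate
16 | methyl (E)-3-methoxybut-2-enoate | CO/C(C)=C/C(=O)OC | intermediate
17 | lithium 1,3-dimethoxybuta-1,3-dien-1-olate (ketene acetal geometry undefined) | [Li+].[O-]C(OC)=CC(=C)OC | intermediate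
18 | 1,3-dimethoxy-1-(trimethylsilyloxy)buta-1,3-diene (ketene acetal geometry undefined) | C=C(OC)C=C(OC)O[Si](C)(C)C | intermediate
19 | benzyl 4-{[4,6-dimethoxy-2-pentyl-6-(trimethylsilyloxy)cyclohexa-1,4-diene-1-carbonyl]oxy}-2-methoxy-6-pentylbenzoate (racemic at the acetal carbon) | CCCCCC1=C(C(=O)Oc2cc(CCCCC)c(C(=O)OCc3ccccc3)c(OC)c2)C(OC)(O[Si](C)(C)C)C=C(OC)C1 | intermediate
20 | benzyl 2-methoxy-4-{[4-methoxy-2-pentyl-6-(trimethylsilyloxy)benzoyl]oxy}-6-pentylbenzoate | CCCCCc1cc(OC)cc(O[Si](C)(C)C)c1C(=O)Oc1cc(CCCCC)c(C(=O)OCc2ccccc2)c(OC)c1 | intermediate
21 | benzyl 4-[(2-hydroxy-4-methoxy-6-pentylbenzoyl)oxy]-2-methoxy-6-pentylbenzoate | CCCCCc1cc(OC)cc(O)c1C(=O)Oc1cc(CCCCC)c(C(=O)OCc2ccccc2)c(OC)c1 | intermediate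
22 | 2'-O-methylperlatolic acid | CCCCCc1cc(OC)cc(O)c1C(=O)Oc1cc(CCCCC)c(C(=O)O)c(OC)c1 | target

## Step count and risk

Total step count: 10. Longest linear sequence: 7 (steps 2, 3, 4, 5, 6, 9, 10). Steps 1, 7 and 8 are side branches that supply 2 and 18.

**Step 9 (key step).**
- What may go wrong: acyl transfer. The aryl ester of 13 is an activated acyl donor, and at 100 °C the ketene acetal or the methanol released on aromatisation may cleave it before the β-alkyl-substituted triple bond has cycloadded. A second failure is thermal decay of the diene (silyl migration, oligomerisation) over the long reaction time.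
- Fallback: the ring construction is moved off the depside and the rings are joined afterwards. It sets out from 2, which is heated with 18 under the conditions of step 9 and worked up with acid to give benzyl 2-hydroxy-4-methoxy-6-pentylbenzoate F1. Hydrogenolysis (H2, Pd/C, EtOAc) gives 2-hydroxy-4-methoxy-6-pentylbenzoic acid F2. Condensation of F2 with phenol 12 through the mixed anhydride formed with trifluoroacetic anhydride (toluene, rt) comes back to the route at 21.
- Cost: two extra steps and the hindered coupling that the main route avoids.

**Step 5.**
- What may go wrong: loss of the diene and of the oxygen differentiation. Diene 9 is a ketene dimethyl acetal and very sensitive to traces of acid and moisture. Hydrolysis of the diene before the cycloaddition, or of the acetal carbon of 10 before the elimination, would leave a free hydroxyl group at C2' or no ring at all.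
- Fallback: the two oxygens are differentiated by chelation and not by the diene. Methyl acetoacetate 14 is silylated (Me3SiCl, Et3N) to methyl 3-(trimethylsilyloxy)but-2-enoate F3, and then (LiN(iPr)2, Me3SiCl, THF, −78 °C) to 1-methoxy-1,3-bis(trimethylsilyloxy)buta-1,3-diene F4. The fallback sets out from 2, which is heated with F4 and worked up with acid to give benzyl 2,4-dihydroxy-6-pentylbenzoate F5. The non-chelated 4-hydroxyl group of F5 is esterified with 1 (DCC, DMAP cat.) to benzyl 2-hydroxy-4-(oct-2-ynoyloxy)-6-pentylbenzoate F6. The chelated 2-hydroxyl group is then methylated without base (MeI, Ag2O, CH2Cl2), which comes back to the route at 13.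

**Step 3.**
- What may go wrong: over-addition of methoxide. The ketene acetal 8 is itself a Michael acceptor, so local excess of methoxide adds a third time, or cleaves the acetyl group.
- Fallback: the over-addition is made the route. It sets out from 6, which with three equivalents of NaOMe in MeOH is taken on purpose to the orthoester 4,4,4-trimethoxybutan-2-one F7. β-Elimination of methanol on distillation from a trace of KHSO4 comes back to the route at 8.

## Further compounds

F1 | step 9 | benzyl 2-hydroxy-4-methoxy-6-pentylbenzoate | CCCCCc1cc(OC)cc(O)c1C(=O)OCc1ccccc1
F2 | step 9 | 2-hydroxy-4-methoxy-6-pentylbenzoic acid | CCCCCc1cc(OC)cc(O)c1C(=O)O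
F3 | step 5 | methyl 3-(trimethylsilyloxy)but-2-enoate (double-bond geometry undefined) | COC(=O)C=C(C)O[Si](C)(C)C
F4 | step 5 | 1-methoxy-1,3-bis(trimethylsilyloxy)buta-1,3-diene | C=C(O[Si](C)(C)C)C=C(OC)O[Si](C)(C)C
F5 | step 5 | benzyl 2,4-dihydroxy-6-pentylbenzoate | CCCCCc1cc(O)cc(O)c1C(=O)OCc1ccccc1
F6 | step 5 | benzyl 2-hydroxy-4-(oct-2-ynoyloxy)-6-pentylbenzoate | CCCCCC#CC(=O)Oc1cc(CCCCC)c(C(=O)OCc2ccccc2)c(O)c1
F7 | step 3 | 4,4,4-trimethoxybutan-2-one | CC(=O)CC(OC)(OC)OC
A1 | alternative 1 | 2-(benzyloxy)-4-methoxy-6-pentylbenzoic acid | CCCCCc1cc(OC)cc(OCc2ccccc2)c1C(=O)O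
A2 | alternative 1 | benzyl 4-{[2-(benzyloxy)-4-methoxy-6-pentylbenzoyl]oxy}-2-methoxy-6-pentylbenzoate | CCCCCc1cc(OC)cc(OCc2ccccc2)c1C(=O)Oc1cc(CCCCC)c(C(=O)OCc2ccccc2)c(OC)c1
A3 | alternative 2 | 6-(2,4-dioxononyl)-2,2-dimethyl-4H-1,3-dioxin-4-one | CCCCCC(=O)CC(=O)CC1=CC(=O)OC(C)(C)O1
A4 | alternative 2 | benzyl 2-methoxy-6-pentyl-4-[(3,5,7-trioxododecanoyl)oxy]benzoate | CCCCCC(=O)CC(=O)CC(=O)CC(=O)Oc1cc(CCCCC)c(C(=O)OCc2ccccc2)c(OC)c1
A5 | alternative 2 | benzyl 4-[(2,4-dihydroxy-6-pentylbenzoyl)oxy]-2-methoxy-6-pentylbenzoate | CCCCCc1cc(O)cc(O)c1C(=O)Oc1cc(CCCCC)c(C(=O)OCc2ccccc2)c(OC)c1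
A6 | alternative 2 | 4-hydroxy-6-(2-oxoheptyl)-2H-pyran-2-one | CCCCCC(=O)CC1=CC(O)=CC(=O)O1
A7 | alternative 3 | benzyl 2-methoxy-4-[(3-oxobutanoyl)oxy]-6-pentylbenzoate | CC(=O)CC(=O)Oc1cc(CCCCC)c(C(=O)OCc2ccccc2)c(OC)c1
A8 | alternative 3 | benzyl 4-{[1,3-bis(trimethylsilyloxy)buta-1,3-dien-1-yl]oxy}-2-methoxy-6-pentylbenzoate | C=C(O[Si](C)(C)C)C=C(O[Si](C)(C)C)Oc1cc(CCCCC)c(C(=O)OCc2ccccc2)c(OC)c1
A9 | alternative 3 | 1,1-dimethoxyoct-1-en-3-one | CCCCCC(=O)C=C(OC)OC
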